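**Retrosynthetic overview**
1. Ring A is bought as 2,4-dihydroxyacetophenone 1 and ring B as 4-hydroxybenzaldehyde 2; the C2–C3 alkene joining them (chalcone 3) is an aldol disconnection.
2. Key disconnection: the two C–O bonds of ring C (C3–OH and O1–C2), traced back through epoxide 4 of chalcone 3. Their enantioselective construction closes ring C as trans-dihydroflavonol 5 and sets C2 and C3.
3. Rings D, E and F (the whole lower unit with its two stereocentres) are bought as (−)-epicatechin 6.
4. Last disconnection: the C4–C8 interflavan bond. Benzylic diol 7 (from 5) is ionised at C4 and captured by C8 of 6 to give target 8; C4 is set by the neighbouring C3–OH.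
5. Ring order: A and B bought, C formed in step 2, D/E/F bought and joined last; no protecting groups.

Assumption: the SMILES is read as upper unit 2S,3R,4R, all-trans; lower unit 2R,3R. L* in step 2 is 1,1'-(propane-1,3-diyl)bis[2-{[2,6-di(propan-2-yl)phenyl]carbamoyl}piperidine 1-oxide] (from enantiopure pipecolic acid). Its sense of induction on this new substrate is checked in the first run, which settles the choice of enantiomer.

**Step 1**
Reactants: 1 2,4-dihydroxyacetophenone; 2 4-hydroxybenzaldehyde
Product: 3 isoliquiritigenin, (E)-1-(2,4-dihydroxyphenyl)-3-(4-hydroxyphenyl)prop-2-en-1-one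
Conditions: KOH (60% aq, 12 equiv), EtOH, 0 °C to rt, 72 h; then 2 M HCl to pH 2
Reagents that add atoms: none
Why: Claisen–Schmidt crossed aldol condensation, in which only the ketone is enolisable and E1cB dehydration gives the conjugated E-enone; no stereocentre is formed.

**Step 2**
Reactants: 3 isoliquiritigenin
Product: 5 (2S,3S)-3,7-dihydroxy-2-(4-hydroxyphenyl)chroman-4-one (ent-garbanzol), via chalcone epoxide 4 (not isolated)
Conditions: Sc(OTf)3 (10 mol%), L* (11 mol%, the enantiomer that gives (2S,3S)-5), 30% aq H2O2 (1.5 equiv), THF, 30 °C, 24 h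
Reagents that add atoms: hydrogen peroxide, OO
Why: Proposed new method: an enantioselective, base-free Algar–Flynn–Oyamada-type epoxidation/cyclisation cascade. The 2'-OH/C=O pair of 3 chelates the two free cis sites of the Sc(OTf)3·L* complex, H2O2 adds to the exposed Cβ si face, and the scandium enolate closes to the (2S,3R)-epoxide 4 (Weitz–Scheffer; sets C3). The same Lewis acid, now bound to the carbonyl and oxirane oxygens, polarises the 4-hydroxybenzylic Cβ–O bond, and the released 2'-OH opens it 6-endo with inversion to give 2,3-trans ring C. Any C2 epimer from a looser SN1 opening re-equilibrates to trans through the same benzylic cation while C3 stays fixed. Redox-inert trivalent scandium and the absence of base spare the free phenols and stop the oxidation at the dihydroflavonol stage. Closest known reaction types: Sc(OTf)3/N,N'-dioxide-catalysed epoxidation of simple chalcones with aqueous H2O2, the racemic alkaline Algar–Flynn–Oyamada reaction, and acid cyclisation of 2'-O-protected chalcone epoxides; none has been run as an asymmetric cascade on an unprotected 2'-hydroxychalcone.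

**Step 3**
Reactants: 5 (2S,3S)-3,7-dihydroxy-2-(4-hydroxyphenyl)chroman-4-one; 6 (−)-epicatechin
Product: 8 target CNP0118995.1, via benzylic diol 7 (not isolated)
Conditions: NaBH4 (4 equiv), EtOH, 0 °C to rt, 2 h, Ar; then added to 6 (4 equiv) in aq HCl (final 0.1 M), rt, 16 h, Ar
Reagents that add atoms: none
Why: NaBH4 reduces the C4 ketone to the diol, and in dilute acid the benzylic 4-OH ionises to the C4 cation stabilised by the para 7-oxygen; C8 of the phloroglucinol ring of 6 captures it in a Friedel–Crafts alkylation on the face anti to the C3–OH (3,4-trans, 4R), so C4 is set by substrate control while C2, C3 and the two stereocentres of 6 are untouched.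

**Compound list**
1 | 2,4-dihydroxyacetophenone | CC(=O)c1ccc(O)cc1O | starting material
2 | 4-hydroxybenzaldehyde | O=Cc1ccc(O)cc1 | starting material
3 | isoliquiritigenin, (E)-1-(2,4-dihydroxyphenyl)-3-(4-hydroxyphenyl)prop-2-en-1-one | O=C(/C=C/c1ccc(O)cc1)c1ccc(O)cc1O | intermediate
4 | (2,4-dihydroxyphenyl)[(2S,3R)-3-(4-hydroxyphenyl)oxiran-2-yl]methanone (trans-epoxide) | O=C(c1ccc(O)cc1O)[C@H]1O[C@@H]1c1ccc(O)cc1 | intermediate
5 | (2S,3S)-3,7-dihydroxy-2-(4-hydroxyphenyl)-2,3-dihydro-4H-chromen-4-one (ent-garbanzol, 2,3-trans) | O=C1c2ccc(O)cc2O[C@@H](c2ccc(O)cc2)[C@@H]1O | intermediate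
6 | (−)-epicatechin, (2R,3R)-2-(3,4-dihydroxyphenyl)-3,4-dihydro-2H-chromene-3,5,7-triol | Oc1cc(O)c2c(c1)O[C@H](c1ccc(O)c(O)c1)[C@H](O)C2 | starting material
7 | (2S,3R,4S)-2-(4-hydroxyphenyl)-3,4-dihydro-2H-chromene-3,4,7-triol (2,3-trans-3,4-trans; the minor 4R epimer reacts alike) | Oc1ccc([C@@H]2Oc3cc(O)ccc3[C@H](O)[C@H]2O)cc1 | intermediate
8 | (2R,3R)-2-(3,4-dihydroxyphenyl)-8-[(2S,3R,4R)-3,7-dihydroxy-2-(4-hydroxyphenyl)-3,4-dihydro-2H-chromen-4-yl]-3,4-dihydro-2H-chromene-3,5,7-triol | Oc1ccc([C@@H]2Oc3cc(O)ccc3[C@H](c3c(O)cc(O)c4c3O[C@H](c3ccc(O)c(O)c3)[C@H](O)C4)[C@H]2O)cc1 | target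

**Totals**
Total step count: 3. Longest linear sequence: 3 (1 → 3 → 5 → 8).

**Steps most likely to fail, with fallbacks**

Step 2 (the new cascade). Risks are slow epoxidation of the electron-rich enone, competing oxa-Michael closure to the flavanone, aroyl shift of the opened epoxide towards an isoflavone, and low ee. The ee of 5 can be raised by recrystallisation, and residual ent-5 would only give separable diastereomers in step 3. The fallback uses known chemistry, sets out from 3 and returns at 5. Compound 3 is fully protected (MOMCl, NaH, DMF, 0 °C) to give (E)-2',4,4'-tris(methoxymethoxy)chalcone F4. Juliá–Colonna epoxidation (poly-D-leucine, urea–H2O2, DBU, THF, rt) gives [2,4-bis(methoxymethoxy)phenyl]{(2S,3R)-3-[4-(methoxymethoxy)phenyl]oxiran-2-yl}methanone F5. Treatment with 3 M HCl in MeOH at 50 °C removes the three acetals and closes ring C at the benzylic carbon to give trans-dihydroflavonol 5.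

Step 3 (reduction/coupling). Risks are the C6-linked regioisomer, the 3,4-cis (4α) epimer, and trimers; 8 is expected as the major dimer, to be separated on Sephadex LH-20 and reverse-phase HPLC, with excess 6 recovered. The fallback sets out from 5 and returns at 8. Compound 5 is reduced (NaBH4, EtOH) and diol 7 is isolated. Diol 7 is converted (BnSH, AcOH, EtOH, 60 °C) into (2S,3S,4S)-4-(benzylsulfanyl)-2-(4-hydroxyphenyl)-3,4-dihydro-2H-chromene-3,7-diol F6. This thioether is activated with AgBF4 (2.5 equiv) in THF at 0 °C in the presence of 6 (4 equiv), which generates the C4 cation stoichiometrically under aprotic, non-equilibrating conditions and gives 8.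

Step 1 (unprotected aldol). The risk is low conversion, because the phenolates deactivate both partners. The fallback sets out from 1 and 2 and returns at 3. Compound 1 is mono-protected (MOMCl, K2CO3, acetone) to give 1-[2-hydroxy-4-(methoxymethoxy)phenyl]ethanone F1. Compound 2 is protected (MOMCl, iPr2NEt, CH2Cl2) to give 4-(methoxymethoxy)benzaldehyde F2. Condensation (KOH, EtOH, rt) gives (E)-2'-hydroxy-4,4'-bis(methoxymethoxy)chalcone F3, and 3 M HCl in MeOH (reflux, 15 min) releases 3.

**Further compounds**
F1 | step 1 | 1-[2-hydroxy-4-(methoxymethoxy)phenyl]ethanone | CC(=O)c1ccc(OCOC)cc1O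
F2 | step 1 | 4-(methoxymethoxy)benzaldehyde | O=Cc1ccc(OCOC)cc1
F3 | step 1 | (E)-1-[2-hydroxy-4-(methoxymethoxy)phenyl]-3-[4-(methoxymethoxy)phenyl]prop-2-en-1-one | O=C(/C=C/c1ccc(OCOC)cc1)c1ccc(OCOC)cc1O
F4 | step 2 | (E)-1-[2,4-bis(methoxymethoxy)phenyl]-3-[4-(methoxymethoxy)phenyl]prop-2-en-1-one | O=C(/C=C/c1ccc(OCOC)cc1)c1ccc(OCOC)cc1OCOC
F5 | step 2 | [2,4-bis(methoxymethoxy)phenyl]{(2S,3R)-3-[4-(methoxymethoxy)phenyl]oxiran-2-yl}methanone | O=C(c1ccc(OCOC)cc1OCOC)[C@H]1O[C@@H]1c1ccc(OCOC)cc1
F6 | step 3 | (2S,3S,4S)-4-(benzylsulfanyl)-2-(4-hydroxyphenyl)-3,4-dihydro-2H-chromene-3,7-diol | Oc1ccc([C@@H]2Oc3cc(O)ccc3[C@H](SCc3ccccc3)[C@H]2O)cc1
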